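**Strategy.** The pyranone ring C of the isoflavanone is cut at C2–C3 and C4–C4a. This leaves ring A with O1 and the C2 methylene as an aryloxymethyl cation (a 2-oxonia-diene C4a=C8a–O1=C2) and ring B with C3–C4 as an aryl ynamide. One cationic [4+2] annulation joins them: the ynamide carbon bearing ring B attacks C2, and the resulting keteniminium carbon acylates C4a, which lies ortho to O1 and para to the C7 oxygen. Hydrolysis of the enamide gives the racemic ketone. Both prenyl groups then enter by a twofold Stille coupling at bromine placeholders, and C3 is set by transfer hydrogenation with dynamic kinetic resolution followed by reoxidation.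

Key step: step 6

Remark: C3 of the target is (S) (priorities C4 > C2 > aryl C1' > H).
Assumption: the usual facial preference of the Noyori–Ikariya catalyst (the (S,S)-ligand gives the S-configured benzylic alcohol) is taken to hold for ketone 11; if a test shows the opposite, the (R,R)-complex is used and nothing else changes.

**Route**

Step 1
Reactants: 1 4-bromobenzene-1,3-diol
Product: 3 [2-bromo-5-(methylsulfanylmethoxy)phenoxy]triisopropylsilane, via sodium 2-bromo-5-(methylsulfanylmethoxy)phenolate 2 (not isolated)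
Conditions: NaH (2.2 equiv), DMF, 0 °C; ClCH2SMe (1.0 equiv), −20 to 0 °C; then TIPSCl (1.2 equiv), 0 °C to rt
Reagents that add atoms: chloromethyl methyl sulfide, CSCCl; chlorotriisopropylsilane, CC(C)[Si](Cl)(C(C)C)C(C)C
Why: Williamson etherification of the dianion, in which the phenoxide para to bromine is the more basic and less hindered oxygen and should take the single equivalent of alkyl chloride, after which the remaining ortho-bromo phenoxide is silylated in the same flask.

Step 2
Reactants: 3 [2-bromo-5-(methylsulfanylmethoxy)phenoxy]triisopropylsilane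
Product: 4 [2-bromo-5-(chloromethoxy)phenoxy]triisopropylsilane
Conditions: SO2Cl2 (1.05 equiv), CH2Cl2, −78 to 0 °C; volatiles removed in vacuo, used crude
Reagents that add atoms: sulfuryl chloride, O=S(=O)(Cl)Cl
Why: Chlorinolysis of the O,S-acetal (S-chlorination, loss of MeSCl to the oxocarbenium ion, chloride return) is the standard conversion of a methylthiomethyl aryl ether into the aryl chloromethyl ether, and reaction at sulfur should be far faster than ring chlorination.

Step 3
Reactants: 5 3-bromo-4-hydroxybenzaldehyde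
Product: 6 3-bromo-4-(triisopropylsilyloxy)benzaldehyde
Conditions: TIPSCl, imidazole, DMF, rt
Reagents that add atoms: chlorotriisopropylsilane, CC(C)[Si](Cl)(C(C)C)C(C)C
Why: Imidazole-promoted O-silylation of the phenol gives a silyl ether that should withstand the base, Lewis acid and palladium steps that follow.

Step 4
Reactants: 6 3-bromo-4-(triisopropylsilyloxy)benzaldehyde
Product: 7 [2-bromo-4-(2,2-dibromoethenyl)phenoxy]triisopropylsilane
Conditions: CBr4, PPh3, CH2Cl2, 0 °C
Reagents that add atoms: tetrabromomethane, BrC(Br)(Br)Br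
Why: Ramirez dibromo-olefination (first stage of the Corey–Fuchs sequence) of an aromatic aldehyde by the dibromomethylene ylide made in situ.

Step 5
Reactants: 7 [2-bromo-4-(2,2-dibromoethenyl)phenoxy]triisopropylsilane
Product: 8 N-{[3-bromo-4-(triisopropylsilyloxy)phenyl]ethynyl}-N,4-dimethylbenzenesulfonamide
Conditions: CuI (12 mol%), N,N'-dimethylethylenediamine (18 mol%), Cs2CO3, 1,4-dioxane, 60 °C
Reagents that add atoms: N-methyl-4-methylbenzenesulfonamide, CNS(=O)(=O)c1ccc(C)cc1
Why: Copper-catalysed Ullmann–Goldberg-type amidation of the 1,1-dibromoalkene followed by base-induced dehydrobromination gives the ynamide, and the hindered aryl bromide should be inert at this temperature.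

Step 6
Reactants: 4 [2-bromo-5-(chloromethoxy)phenoxy]triisopropylsilane; 8 N-{[3-bromo-4-(triisopropylsilyloxy)phenyl]ethynyl}-N,4-dimethylbenzenesulfonamide (1.2 equiv)
Product: 10 rac-6-bromo-3-[3-bromo-4-(triisopropylsilyloxy)phenyl]-7-(triisopropylsilyloxy)-2,3-dihydro-4H-chromen-4-one, via 4-(N-methyl-N-tosylamino)-2H-chromene enamide 9 (not isolated)
Conditions: AgNTf2 (1.1 equiv), 2,6-di-tert-butyl-4-methylpyridine (1.5 equiv), CH2Cl2, −78 to −20 °C; then 2 M HCl, THF, rt
Reagents that add atoms: water, O
Why: Proposed new method: chloride abstraction from 4 by AgNTf2 should give the aryloxymethyl cation (a 2-oxonia-diene), whose CH2 carbon is attacked by the aryl-bearing β-carbon of ynamide 8 (C2–C3 bond); the resulting keteniminium ion is then trapped by the ring A carbon ortho to O1 in a Friedel–Crafts step (C4–C4a bond), giving enamide 9 after proton loss to the hindered pyridine, and aqueous acid hydrolyses 9 to ketone 10. The closest known reaction types are the oxa-Povarov [4+2] annulation of aryl oxocarbenium ions with alkenes, the cationic [4+2] annulation of arylthionium ions with alkynes, and Friedel–Crafts ring closures of keteniminium ions made from ynamides. The pyranone ring closes in a six-membered mode by attack on the sp carbon of the keteniminium ion (exo with respect to its C=N bond, the C3=C4 bond staying inside the ring), which is unstrained. C3 is sp2 in 9 and becomes a stereocentre only on hydrolysis, without control, so 10 is racemic and the configuration is left to step 8. The cation must choose the ynamide over the arenes, which the much higher nucleophilicity of the ynamide β-carbon, its excess and the low temperature should secure, and the nitrogen polarisation of the ynamide fixes which alkyne carbon bonds to C2. Ring closure must occur at the right carbon, which is favoured because that carbon is para to the silyloxy group and unhindered, whereas the other ortho carbon is flanked by the triisopropylsilyloxy group.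

Step 7
Reactants: 10 rac-6-bromo-3-[3-bromo-4-(triisopropylsilyloxy)phenyl]-7-(triisopropylsilyloxy)-2,3-dihydro-4H-chromen-4-one
Product: 11 rac-6-(3-methylbut-2-enyl)-3-[3-(3-methylbut-2-enyl)-4-(triisopropylsilyloxy)phenyl]-7-(triisopropylsilyloxy)-2,3-dihydro-4H-chromen-4-one
Conditions: prenylSnBu3 (2.6 equiv), Pd(PPh3)4 (10 mol%), DMF, 100 °C
Reagents that add atoms: tributyl(3-methylbut-2-en-1-yl)stannane, CC(C)=CC[Sn](CCCC)(CCCC)CCCC
Why: Twofold Stille coupling of the two aryl bromides with the prenylstannane, which should deliver the linear (α-coupled) prenyl arenes under base-free conditions that leave the ketone and silyl ethers alone.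

Step 8
Reactants: 11 rac-6-(3-methylbut-2-enyl)-3-[3-(3-methylbut-2-enyl)-4-(triisopropylsilyloxy)phenyl]-7-(triisopropylsilyloxy)-2,3-dihydro-4H-chromen-4-one
Product: 12 (3S,4S)-6-(3-methylbut-2-enyl)-3-[3-(3-methylbut-2-enyl)-4-(triisopropylsilyloxy)phenyl]-7-(triisopropylsilyloxy)-3,4-dihydro-2H-chromen-4-ol (3,4-cis)
Conditions: RuCl[(S,S)-TsDPEN](p-cymene) (2 mol%), HCO2H/Et3N (1:3), EtOAc, 40 °C
Reagents that add atoms: none
Why: Noyori–Ikariya asymmetric transfer hydrogenation with dynamic kinetic resolution, in which the (S,S)-ligand directs hydride to the carbonyl face that gives the 4S alcohol and hydride adds anti to the C3 aryl group, so only the (3S)-ketone reacts fast while the (3R)-ketone racemises through its enol under the amine; this sets C3 as S, with C4 as a temporary centre.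

Step 9
Reactants: 12 (3S,4S)-6-(3-methylbut-2-enyl)-3-[3-(3-methylbut-2-enyl)-4-(triisopropylsilyloxy)phenyl]-7-(triisopropylsilyloxy)-3,4-dihydro-2H-chromen-4-ol
Product: 13 (3S)-6-(3-methylbut-2-enyl)-3-[3-(3-methylbut-2-enyl)-4-(triisopropylsilyloxy)phenyl]-7-(triisopropylsilyloxy)-2,3-dihydro-4H-chromen-4-one
Conditions: Dess–Martin periodinane, CH2Cl2, 0 °C to rt; pH 7 buffer/Na2S2O3 work-up
Reagents that add atoms: none
Why: Dess–Martin oxidation of the benzylic alcohol under non-basic conditions removes the temporary C4 centre without enolising the C3 centre.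

Step 10
Reactants: 13 (3S)-6-(3-methylbut-2-enyl)-3-[3-(3-methylbut-2-enyl)-4-(triisopropylsilyloxy)phenyl]-7-(triisopropylsilyloxy)-2,3-dihydro-4H-chromen-4-one
Product: 14 (3S)-7-hydroxy-3-[4-hydroxy-3-(3-methylbut-2-enyl)phenyl]-6-(3-methylbut-2-enyl)-2,3-dihydro-4H-chromen-4-one
Conditions: Bu4NF/AcOH (1:1), THF, 0 °C
Reagents that add atoms: none
Why: Fluoride cleavage of both aryl silyl ethers, buffered with acetic acid so that each phenoxide is protonated at once and the base-labile C3 centre and the prenyl groups should be left untouched.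

**Compound list**

1 | 4-bromobenzene-1,3-diol | Oc1ccc(Br)c(O)c1 | starting material
2 | sodium 2-bromo-5-(methylsulfanylmethoxy)phenolate | [Na+].[O-]c1cc(OCSC)ccc1Br | intermediate (not isolated)
3 | [2-bromo-5-(methylsulfanylmethoxy)phenoxy]triisopropylsilane | CSCOc1ccc(Br)c(O[Si](C(C)C)(C(C)C)C(C)C)c1 | intermediate
4 | [2-bromo-5-(chloromethoxy)phenoxy]triisopropylsilane | ClCOc1ccc(Br)c(O[Si](C(C)C)(C(C)C)C(C)C)c1 | intermediate
5 | 3-bromo-4-hydroxybenzaldehyde | O=Cc1ccc(O)c(Br)c1 | starting material
6 | 3-bromo-4-(triisopropylsilyloxy)benzaldehyde | O=Cc1ccc(O[Si](C(C)C)(C(C)C)C(C)C)c(Br)c1 | intermediate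
7 | [2-bromo-4-(2,2-dibromoethenyl)phenoxy]triisopropylsilane | BrC(Br)=Cc1ccc(O[Si](C(C)C)(C(C)C)C(C)C)c(Br)c1 | intermediate
8 | N-{[3-bromo-4-(triisopropylsilyloxy)phenyl]ethynyl}-N,4-dimethylbenzenesulfonamide | CN(C#Cc1ccc(O[Si](C(C)C)(C(C)C)C(C)C)c(Br)c1)S(=O)(=O)c1ccc(C)cc1 | intermediate
9 | N-{6-bromo-3-[3-bromo-4-(triisopropylsilyloxy)phenyl]-7-(triisopropylsilyloxy)-2H-chromen-4-yl}-N,4-dimethylbenzenesulfonamide | CN(C1=C(c2ccc(O[Si](C(C)C)(C(C)C)C(C)C)c(Br)c2)COc2cc(O[Si](C(C)C)(C(C)C)C(C)C)c(Br)cc21)S(=O)(=O)c1ccc(C)cc1 | intermediate (not isolated)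
10 | rac-6-bromo-3-[3-bromo-4-(triisopropylsilyloxy)phenyl]-7-(triisopropylsilyloxy)-2,3-dihydro-4H-chromen-4-one | O=C1c2cc(Br)c(O[Si](C(C)C)(C(C)C)C(C)C)cc2OCC1c1ccc(O[Si](C(C)C)(C(C)C)C(C)C)c(Br)c1 | intermediate
11 | rac-6-(3-methylbut-2-enyl)-3-[3-(3-methylbut-2-enyl)-4-(triisopropylsilyloxy)phenyl]-7-(triisopropylsilyloxy)-2,3-dihydro-4H-chromen-4-one | CC(C)=CCc1cc(C2COc3cc(O[Si](C(C)C)(C(C)C)C(C)C)c(CC=C(C)C)cc3C2=O)ccc1O[Si](C(C)C)(C(C)C)C(C)C | intermediate
12 | (3S,4S)-6-(3-methylbut-2-enyl)-3-[3-(3-methylbut-2-enyl)-4-(triisopropylsilyloxy)phenyl]-7-(triisopropylsilyloxy)-3,4-dihydro-2H-chromen-4-ol | CC(C)=CCc1cc([C@H]2COc3cc(O[Si](C(C)C)(C(C)C)C(C)C)c(CC=C(C)C)cc3[C@H]2O)ccc1O[Si](C(C)C)(C(C)C)C(C)C | intermediate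
13 | (3S)-6-(3-methylbut-2-enyl)-3-[3-(3-methylbut-2-enyl)-4-(triisopropylsilyloxy)phenyl]-7-(triisopropylsilyloxy)-2,3-dihydro-4H-chromen-4-one | CC(C)=CCc1cc([C@H]2COc3cc(O[Si](C(C)C)(C(C)C)C(C)C)c(CC=C(C)C)cc3C2=O)ccc1O[Si](C(C)C)(C(C)C)C(C)C | intermediate
14 | (3S)-7-hydroxy-3-[4-hydroxy-3-(3-methylbut-2-enyl)phenyl]-6-(3-methylbut-2-enyl)-2,3-dihydro-4H-chromen-4-one | CC(C)=CCc1cc([C@H]2COc3cc(O)c(CC=C(C)C)cc3C2=O)ccc1O | target

**Summary**

Total step count: 10. Longest linear sequence: 8 steps (steps 3, 4, 5, 6, 7, 8, 9, 10).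

Steps most likely to fail:

1. Step 6 (proposed new method). The aryloxymethyl cation may be consumed by Friedel–Crafts attack on the electron-rich arenes (oligomerisation) faster than it is captured by the ynamide, or the keteniminium ion may be intercepted before ring closure. The fallback sets out from ynamide 8 and chloromethyl ether 4 and comes back at ketone 10, using only known reaction types. Acid-catalysed hydration of 8 (TsOH·H2O, wet CH2Cl2, rt) would give 2-[3-bromo-4-(triisopropylsilyloxy)phenyl]-N-methyl-N-tosylacetamide F1. Its lithium enolate (LiHMDS, THF, −78 °C) would be alkylated by 4 to rac-3-[4-bromo-3-(triisopropylsilyloxy)phenoxy]-2-[3-bromo-4-(triisopropylsilyloxy)phenyl]-N-methyl-N-tosylpropanamide F2, making the C2–C3 bond. An intramolecular Friedel–Crafts acylation of this activated amide (TfOH, CH2Cl2, 0 °C) would then close C4–C4a to 10. The price is that the two bonds are made in separate operations.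

2. Step 7. Oxidative addition at the two hindered, electron-rich bromides ortho to silyloxy groups may be slow, with protodebromination or branched (γ) coupling of the prenyl unit competing. The fallback sets out from dibromide 10 and comes back at 11. A twofold Stille coupling with allyltributylstannane (Pd(PPh3)4, DMF, 90 °C), which has no α/γ ambiguity and is less hindered, would give rac-6-allyl-3-[3-allyl-4-(triisopropylsilyloxy)phenyl]-7-(triisopropylsilyloxy)-2,3-dihydro-4H-chromen-4-one F3. Olefin cross-metathesis with excess 2-methyl-2-butene (second-generation Grubbs catalyst, CH2Cl2, 40 °C) would convert both allyl groups into prenyl groups to give 11.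

3. Step 8. Racemisation of the ketone at C3 may be slower than reduction of the slow enantiomer, so the dynamic resolution degrades into a simple kinetic resolution, or hydride delivery may not be fully anti to the aryl group. The fallback sets out from racemic ketone 11 and comes back at 13, bypassing alcohol 12 and step 9. O-Acylation of the potassium enolate (KHMDS, THF, −78 °C, then allyl chloroformate) would give allyl 6-(3-methylbut-2-enyl)-3-[3-(3-methylbut-2-enyl)-4-(triisopropylsilyloxy)phenyl]-7-(triisopropylsilyloxy)-2H-chromen-4-yl carbonate F4. Palladium-catalysed decarboxylative enantioselective protonation (Pd2(dba)3, (S)-t-BuPHOX, Meldrum's acid, 1,4-dioxane, rt to 40 °C) would protonate the chiral palladium enolate at C3 to give 13. The ligand enantiomer that delivers the (S)-ketone would be fixed by a small-scale test.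

**Further compounds**

F1 | step 6 | 2-[3-bromo-4-(triisopropylsilyloxy)phenyl]-N-methyl-N-tosylacetamide | CN(C(=O)Cc1ccc(O[Si](C(C)C)(C(C)C)C(C)C)c(Br)c1)S(=O)(=O)c1ccc(C)cc1
F2 | step 6 | rac-3-[4-bromo-3-(triisopropylsilyloxy)phenoxy]-2-[3-bromo-4-(triisopropylsilyloxy)phenyl]-N-methyl-N-tosylpropanamide | CN(C(=O)C(COc1ccc(Br)c(O[Si](C(C)C)(C(C)C)C(C)C)c1)c1ccc(O[Si](C(C)C)(C(C)C)C(C)C)c(Br)c1)S(=O)(=O)c1ccc(C)cc1
F3 | step 7 | rac-6-allyl-3-[3-allyl-4-(triisopropylsilyloxy)phenyl]-7-(triisopropylsilyloxy)-2,3-dihydro-4H-chromen-4-one | C=CCc1cc(C2COc3cc(O[Si](C(C)C)(C(C)C)C(C)C)c(CC=C)cc3C2=O)ccc1O[Si](C(C)C)(C(C)C)C(C)C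
F4 | step 8 | allyl 6-(3-methylbut-2-enyl)-3-[3-(3-methylbut-2-enyl)-4-(triisopropylsilyloxy)phenyl]-7-(triisopropylsilyloxy)-2H-chromen-4-yl carbonate | C=CCOC(=O)OC1=C(c2ccc(O[Si](C(C)C)(C(C)C)C(C)C)c(CC=C(C)C)c2)COc2cc(O[Si](C(C)C)(C(C)C)C(C)C)c(CC=C(C)C)cc21
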